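All runs were computed with constants of no real substance, noise included.

1. In a one-step world, where substrate and partner meet once on the free catalyst, each charge would act with a whole power, and the powers could be read from any two flasks. These flasks show a slow start, so the powers have to be measured.

| setting | Monday's | Sunday's | Wednesday's | Saturday's | Tuesday's |
|---|---|---|---|---|---|
| substrate | 0.250 M | 0.500 M | 0.250 M | 0.250 M | 0.0830 M |
| partner | 0.250 M | 0.250 M | 0.120 M | 0.250 M | 0.0830 M |
| free catalyst | 0.0200 M | 0.0200 M | 0.0200 M | 0.0300 M | 0.0200 M |
| time |  |  |  |  | 27 min |

| Monday's run: time / min | Monday's run: [target] / M | Sunday's run: time / min | Sunday's run: [target] / M | Wednesday's run: time / min | Wednesday's run: [target] / M | Saturday's run: time / min | Saturday's run: [target] / M |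
|---|---|---|---|---|---|---|---|
| 3.4 | 0.004 | 3.4 | 0.011 | 3.4 | 0 | 3.4 | 0.008 |
| 6.8 | 0.018 | 6.8 | 0.023 | 6.8 | 0.010 | 6.8 | 0.029 |
| 10 | 0.038 | 10 | 0.038 | 10 | 0.021 | 10 | 0.046 |
| 14 | 0.048 | 14 | 0.070 | 14 | 0.034 | 14 | 0.072 |
| 17 | 0.069 | 17 | 0.084 | 17 | 0.037 | 17 | 0.090 |
| 20 | 0.082 | 20 | 0.115 | 20 | 0.045 | 20 | 0.101 |
| 24 | 0.099 | 24 | 0.140 | 24 | 0.053 | 24 | 0.129 |
| 27 | 0.110 | 27 | 0.161 | 27 | 0.061 | 27 | 0.146 |

(scatter of a reading: 0.003 M)

- the power of [partner] that the first rate follows, about the charge of the Monday's run; measure it at two percent of substrate made into target
- the power of [free catalyst] that the first rate follows, about the charge of the Monday's run; measure it at two percent of substrate made into target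
- target in the Tuesday's run at 27 min, as a share of the substrate charged

- Overall: substrate + partner -> target, with free catalyst as catalyst.
- Constant volume, constant temperature.
- Readings of a species count what is bound in complexes too.
- An order is taken over about fifteen percent of the charge, up and down.

2. The measure is the log-slope, the logarithm of the ratio of target between two runs divided by the logarithm of the ratio of their charges. Monday's and Wednesday's runs at 27 min give a partner log-slope of 0.803, with a scatter of 0.0766. Saturday's and Monday's runs give a catalyst log-slope of 0.698, and Sunday's and Monday's runs give a substrate log-slope of 0.550.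

3. The objection is that these are amounts gathered over a whole run, whereas the question concerns a rate at 0.00500 M of target, a level close to the scatter of 0.003 M. Moving the partner quotient to the 6.8 min readings gives 0.801, but now with a scatter of 0.468, so the early readings cannot test the late figure. This reckoning therefore keeps 0.803 and 0.698, as upper guides for the partner and with less confidence for the first rate.

4. Tuesday's run divides substrate and partner together, so its slope is the sum, 1.35. Scaling Monday's target by that power gives 29.8 % of Tuesday's substrate. The objection is that Tuesday's substrate lies lower than any charge tried, so the slope is carried outside its range. A summed slope of unity would keep Monday's share of 44.0 %, and this reckoning stays at the lower figure while treating the higher one as its limit of doubt.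

5. The forecast differs from this reckoning: it gives 0.6 for the partner and 0.5 for the catalyst, on the ground that at this small conversion “the apparent orders are pulled down towards half the time-based values”. Separately, it gives 24 % for Tuesday's run, from a rate scaled down from Monday's by the orders read after the slow start and carried over the effective minutes of the run.

6. The simulation gives 0.41, 0.66 and 45.6 %.

    free catalyst + substrate → catalyst-substrate complex (2.760 L mol⁻¹ min⁻¹)
    catalyst-substrate complex + partner → loaded catalyst (5.562 L mol⁻¹ min⁻¹)
    loaded catalyst → target + free catalyst (0.4626 min⁻¹)
    catalyst-substrate complex + substrate ⇌ doubly bound catalyst, settled at all times (7.570 L mol⁻¹)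
    substrate + partner + target → 2 target (0.9000 L² mol⁻² min⁻¹)

Tuesday's share corresponds to a summed log-slope of 0.968, lower than the 1.35 carried there. On Wednesday's run, the simulated rate ratio of 0.71 gives a partner log-slope of 0.464, lower than the 0.803 from the late amounts. The first-rate partner order about Monday's charge owes part of its size to substrate inhibition, the parking of catalyst-substrate complex with substrate as doubly bound catalyst: with the parking taken away, that order falls from 0.41 to 0.24.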